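**Strategy.** Ring B is closed last across its most hindered bond, C9–C10 (labdane numbering). The step exploits that C10 is the methyl-bearing ring-fusion carbon and C9 is β to the C8 carboxyl: hydrogen-atom transfer from an iron hydride to the C1=C10 alkene of an enantiopure 2,6,6-trimethylcyclohex-2-enyl ring A gives the tertiary C10 radical, which adds 6-endo to C9 of a (Z)-acrylate; loss of the C7 acetate then leaves the C7=C8 enoate. One operation sets quaternary C10, C9 and the trans ring fusion, relayed from C5 (CBS reduction, then Claisen rearrangement). The precursor is a monocyclic Morita–Baylis–Hillman-type acetate; C6 oxygenation and the dienyl chain follow.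

Key step: step 6

Remark: ketone 1 and alkyne 5 are taken as purchasable building blocks; atoms are numbered as in the labdane skeleton (C9 and C10 are C1 and C8a of the octahydronaphthalene names).

**Step 1**
Reactants: 1 2,4,4-trimethylcyclohex-2-en-1-one
Product: 2 (1S)-2,4,4-trimethylcyclohex-2-en-1-ol
Conditions: (R)-2-methyl-CBS-oxazaborolidine (10 mol %), BH3·SMe2, THF, −20 °C; MeOH
Reagents that add atoms: none
Why: Corey–Bakshi–Shibata reduction, in which the methyl-substituted alkenyl arm acts as the large group, so the (R)-catalyst should deliver hydride to the face that gives the (S)-carbinol, the stereocenter from which all others are relayed.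

**Step 2**
Reactants: 2 (1S)-2,4,4-trimethylcyclohex-2-en-1-ol
Product: 4 2-[(1R)-2,6,6-trimethylcyclohex-2-en-1-yl]acetaldehyde, via allyl vinyl ether 3 (not isolated)
Conditions: ethyl vinyl ether, Hg(OAc)2 (10 mol %), 35 °C; concentrate; toluene, 150 °C (sealed tube)
Reagents that add atoms: ethyl vinyl ether, C=COCC
Why: Mercury-catalysed transvinylation followed by a Claisen rearrangement, whose suprafacial [3,3] shift across the cyclohexene should form the new C–C bond at C5 on the face the oxygen leaves, transferring the carbinol configuration and moving the alkene to C1=C10.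

**Step 3**
Reactants: 5 4,4-diethoxybut-1-yne
Product: 7 methyl 5,5-diethoxypent-2-ynoate, via lithium acetylide 6 (not isolated)
Conditions: n-BuLi, THF, −78 °C; ClCO2Me, −78 to 0 °C
Reagents that add atoms: methyl chloroformate, COC(=O)Cl
Why: Acylation of a lithium acetylide with a chloroformate is a standard route to alk-2-ynoates and forms no stereocenter.

**Step 4**
Reactants: 7 methyl 5,5-diethoxypent-2-ynoate; 4 2-[(1R)-2,6,6-trimethylcyclohex-2-en-1-yl]acetaldehyde
Product: 9 methyl (2Z)-5,5-diethoxy-2-{1-hydroxy-2-[(1R)-2,6,6-trimethylcyclohex-2-en-1-yl]ethyl}pent-2-enoate as both carbinol epimers, via vinylalane 8 (not isolated)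
Conditions: i-Bu2AlH, NMO, THF, 0 °C; then 4, 0 °C to rt; aq. Rochelle salt
Reagents that add atoms: none
Why: Vinylalumination, in which syn 1,4-hydroalumination of the ynoate gives the α-alumino acrylate 8 that adds to the aldehyde with retention, should give the Morita–Baylis–Hillman-type adduct with the C11 methylene cis to the ester (Z); the new carbinol center is uncontrolled and is destroyed in step 6.

**Step 5**
Reactants: 9 methyl (2Z)-5,5-diethoxy-2-{1-hydroxy-2-[(1R)-2,6,6-trimethylcyclohex-2-en-1-yl]ethyl}pent-2-enoate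
Product: 10 methyl (2Z)-2-{1-acetoxy-2-[(1R)-2,6,6-trimethylcyclohex-2-en-1-yl]ethyl}-5,5-diethoxypent-2-enoate
Conditions: Ac2O, pyridine, DMAP (cat.), CH2Cl2, 0 °C
Reagents that add atoms: acetic anhydride, CC(=O)OC(C)=O
Why: DMAP-catalysed acylation turns the allylic hydroxyl into the leaving group needed for the addition–elimination of step 6 without changing a stereocenter.

**Step 6**
Reactants: 10 methyl (2Z)-2-{1-acetoxy-2-[(1R)-2,6,6-trimethylcyclohex-2-en-1-yl]ethyl}-5,5-diethoxypent-2-enoate
Product: 12 methyl (1S,4aR,8aR)-1-(2,2-diethoxyethyl)-5,5,8a-trimethyl-1,4,4a,5,6,7,8,8a-octahydronaphthalene-2-carboxylate, via β-acetoxy ester 11 (not isolated)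
Conditions: Fe(acac)3 (30 mol %), PhSiH3, EtOH (0.01 M), 60 °C; then DBU, rt
Reagents that add atoms: none
Why: An iron hydride formed from Fe(acac)3 and PhSiH3 should transfer a hydrogen atom to C1 of the electron-rich ring alkene (Markovnikov), the tertiary C10 radical then adds to C9 of the acrylate, and the α-ester radical is reduced by divalent iron to an enolate that expels the C7 acetate, DBU completing the E1cB loss from any protonated 11. The closest known reaction type is the metal-hydride hydrogen-atom-transfer reductive olefin coupling (an intramolecular Giese cyclization) combined with the addition–elimination chemistry of Morita–Baylis–Hillman acetates. Ring B closes in the 6-endo-trig mode, favoured over 5-exo because the ester makes C9 the electrophilic terminus and C8 is fully substituted. C10 is controlled by the C5 stereocenter, since in the chair-like transition state the C5–C6 bond stays equatorial on ring A and C9 bonds equatorially, which makes the methyl axial and the ring fusion trans; C9 is controlled by the (Z)-alkene geometry, which places C11 (trans to C7 on the alkene) equatorial and therefore cis to the C10 methyl. The step needs hydrogen-atom transfer to the ring alkene rather than to the acrylate, secured by the preference of the iron hydride for electron-rich alkenes, and cyclization faster than reduction of the tertiary radical, secured by the short three-atom tether and high dilution.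

**Step 7**
Reactants: 12 methyl (1S,4aR,8aR)-1-(2,2-diethoxyethyl)-5,5,8a-trimethyl-1,4,4a,5,6,7,8,8a-octahydronaphthalene-2-carboxylate
Product: 13 methyl (1S,4aR,8aS)-1-(2,2-diethoxyethyl)-5,5,8a-trimethyl-4-oxo-1,4,4a,5,6,7,8,8a-octahydronaphthalene-2-carboxylate
Conditions: Rh2(cap)4 (cap = caprolactamate, C6H10NO; 1 mol %), t-BuOOH (70% aq.), ClCH2CH2Cl, 40 °C
Reagents that add atoms: tert-butyl hydroperoxide, CC(C)(C)OO
Why: Dirhodium-catalysed allylic oxidation, in which the tert-butylperoxy radical should abstract hydrogen from the C6 methylene (the only secondary position γ to the enoate) and the mixed peroxide collapses to the ketone without touching a stereocenter.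

**Step 8**
Reactants: 13 methyl (1S,4aR,8aS)-1-(2,2-diethoxyethyl)-5,5,8a-trimethyl-4-oxo-1,4,4a,5,6,7,8,8a-octahydronaphthalene-2-carboxylate
Product: 14 methyl (1S,4S,4aR,8aS)-1-(2,2-diethoxyethyl)-4-hydroxy-5,5,8a-trimethyl-1,4,4a,5,6,7,8,8a-octahydronaphthalene-2-carboxylate
Conditions: NaBH4, CeCl3·7H2O, MeOH, −78 to −40 °C
Reagents that add atoms: none
Why: Luche reduction (1,2-selective), in which hydride should attack the C6 ketone from the face opposite the axial C10 and C4 methyl groups and so give the axial alcohol cis to the angular methyl.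

**Step 9**
Reactants: 14 methyl (1S,4S,4aR,8aS)-1-(2,2-diethoxyethyl)-4-hydroxy-5,5,8a-trimethyl-1,4,4a,5,6,7,8,8a-octahydronaphthalene-2-carboxylate
Product: 15 methyl (1S,4S,4aR,8aS)-4-hydroxy-5,5,8a-trimethyl-1-(2-oxoethyl)-1,4,4a,5,6,7,8,8a-octahydronaphthalene-2-carboxylate
Conditions: PPTS, acetone/H2O, 50 °C
Reagents that add atoms: water, O
Why: Mild acid-catalysed acetal hydrolysis should unmask the C12 aldehyde, and the allylic alcohol cannot lactonize because C6 and the ester are trans on the ring alkene.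

**Step 10**
Reactants: 15 methyl (1S,4S,4aR,8aS)-4-hydroxy-5,5,8a-trimethyl-1-(2-oxoethyl)-1,4,4a,5,6,7,8,8a-octahydronaphthalene-2-carboxylate
Product: 16 methyl (1S,4S,4aR,8aS)-4-hydroxy-5,5,8a-trimethyl-1-[(2E)-3-methyl-4-oxobut-2-en-1-yl]-1,4,4a,5,6,7,8,8a-octahydronaphthalene-2-carboxylate
Conditions: Ph3P=C(CH3)CHO, toluene, 90 °C
Reagents that add atoms: 2-(triphenylphosphoranylidene)propanal, CC(C=O)=P(c1ccccc1)(c1ccccc1)c1ccccc1
Why: Wittig reaction with a stabilized ylide, which should react only with the aldehyde and give the (E)-2-methyl enal.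

**Step 11**
Reactants: 16 methyl (1S,4S,4aR,8aS)-4-hydroxy-5,5,8a-trimethyl-1-[(2E)-3-methyl-4-oxobut-2-en-1-yl]-1,4,4a,5,6,7,8,8a-octahydronaphthalene-2-carboxylate
Product: 17 methyl (1S,4S,4aR,8aS)-4-hydroxy-5,5,8a-trimethyl-1-[(2E)-3-methylpenta-2,4-dien-1-yl]-1,4,4a,5,6,7,8,8a-octahydronaphthalene-2-carboxylate
Conditions: Ph3PCH3Br, KN(SiMe3)2 (excess), THF, −78 to 0 °C
Reagents that add atoms: methyltriphenylphosphonium bromide, C[P+](c1ccccc1)(c1ccccc1)c1ccccc1.[Br-]
Why: Wittig methylenation of the enal with the non-stabilized ylide (in excess to allow for the free hydroxyl) should complete the (E)-diene without touching the hindered conjugated ester.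

**Step 12**
Reactants: 17 methyl (1S,4S,4aR,8aS)-4-hydroxy-5,5,8a-trimethyl-1-[(2E)-3-methylpenta-2,4-dien-1-yl]-1,4,4a,5,6,7,8,8a-octahydronaphthalene-2-carboxylate
Product: 19 (1S,4S,4aR,8aS)-4-hydroxy-5,5,8a-trimethyl-1-[(2E)-3-methylpenta-2,4-dien-1-yl]-1,4,4a,5,6,7,8,8a-octahydronaphthalene-2-carboxylic acid, via lithium carboxylate 18 (not isolated)
Conditions: LiOH, THF/MeOH/H2O, 40 °C; then 1 M HCl to pH 4, 0 °C
Reagents that add atoms: lithium hydroxide, [Li+].[OH-]
Why: Saponification (acyl–oxygen cleavage) of the methyl ester is placed before acetylation so that no acetate has to survive base.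

**Step 13**
Reactants: 19 (1S,4S,4aR,8aS)-4-hydroxy-5,5,8a-trimethyl-1-[(2E)-3-methylpenta-2,4-dien-1-yl]-1,4,4a,5,6,7,8,8a-octahydronaphthalene-2-carboxylic acid
Product: 21 (1S,4S,4aR,8aS)-4-acetoxy-5,5,8a-trimethyl-1-[(2E)-3-methylpenta-2,4-dien-1-yl]-1,4,4a,5,6,7,8,8a-octahydronaphthalene-2-carboxylic acid, via mixed anhydride 20 (not isolated)
Conditions: Ac2O, pyridine, DMAP (cat.), rt; then THF/H2O, rt
Reagents that add atoms: acetic anhydride, CC(=O)OC(C)=O
Why: DMAP-catalysed acetylation of the hindered axial C6 hydroxyl, in which the carboxyl is converted in passing to the mixed anhydride 20 that water should hydrolyse at the acetyl carbonyl during work-up.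

**Compound list**
1 | 2,4,4-trimethylcyclohex-2-en-1-one | CC1=CC(C)(C)CCC1=O | starting material
2 | (1S)-2,4,4-trimethylcyclohex-2-en-1-ol | O[C@H]1CCC(C)(C)C=C1C | intermediate
3 | (6S)-6-(ethenyloxy)-1,3,3-trimethylcyclohex-1-ene | C=CO[C@H]1CCC(C)(C)C=C1C | intermediate (not isolated)
4 | 2-[(1R)-2,6,6-trimethylcyclohex-2-en-1-yl]acetaldehyde | O=CC[C@H]1C(C)=CCCC1(C)C | intermediate
5 | 4,4-diethoxybut-1-yne | C#CCC(OCC)OCC | starting material
6 | lithium 4,4-diethoxybut-1-yn-1-ide | [Li]C#CCC(OCC)OCC | intermediate (not isolated)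
7 | methyl 5,5-diethoxypent-2-ynoate | CCOC(CC#CC(=O)OC)OCC | intermediate
8 | methyl (2E)-2-[bis(2-methylpropyl)alumanyl]-5,5-diethoxypent-2-enoate (Al and vinylic H cis) | COC(=O)/C(=C\CC(OCC)OCC)[Al](CC(C)C)CC(C)C | intermediate (not isolated)
9 | methyl (2Z)-5,5-diethoxy-2-{1-hydroxy-2-[(1R)-2,6,6-trimethylcyclohex-2-en-1-yl]ethyl}pent-2-enoate (both carbinol epimers) | COC(=O)/C(=C\CC(OCC)OCC)C(O)C[C@H]1C(C)=CCCC1(C)C | intermediate
10 | methyl (2Z)-2-{1-acetoxy-2-[(1R)-2,6,6-trimethylcyclohex-2-en-1-yl]ethyl}-5,5-diethoxypent-2-enoate (both acetate epimers) | COC(=O)/C(=C\CC(OCC)OCC)C(OC(C)=O)C[C@H]1C(C)=CCCC1(C)C | intermediate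
11 | methyl 3-acetoxy-1-(2,2-diethoxyethyl)-5,5,8a-trimethyldecahydronaphthalene-2-carboxylate (trans-fused; C1, C4a and C8a arranged as in 12; epimers at C2 and C3) | CCOC(C[C@@H]1C(C(=O)OC)C(OC(C)=O)C[C@@H]2C(C)(C)CCC[C@@]12C)OCC | intermediate (not isolated)
12 | methyl (1S,4aR,8aR)-1-(2,2-diethoxyethyl)-5,5,8a-trimethyl-1,4,4a,5,6,7,8,8a-octahydronaphthalene-2-carboxylate | CCOC(C[C@@H]1C(C(=O)OC)=CC[C@@H]2C(C)(C)CCC[C@@]12C)OCC | intermediate
13 | methyl (1S,4aR,8aS)-1-(2,2-diethoxyethyl)-5,5,8a-trimethyl-4-oxo-1,4,4a,5,6,7,8,8a-octahydronaphthalene-2-carboxylate | CCOC(C[C@@H]1C(C(=O)OC)=CC(=O)[C@@H]2C(C)(C)CCC[C@@]12C)OCC | intermediate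
14 | methyl (1S,4S,4aR,8aS)-1-(2,2-diethoxyethyl)-4-hydroxy-5,5,8a-trimethyl-1,4,4a,5,6,7,8,8a-octahydronaphthalene-2-carboxylate | CCOC(C[C@@H]1C(C(=O)OC)=C[C@H](O)[C@@H]2C(C)(C)CCC[C@@]12C)OCC | intermediate
15 | methyl (1S,4S,4aR,8aS)-4-hydroxy-5,5,8a-trimethyl-1-(2-oxoethyl)-1,4,4a,5,6,7,8,8a-octahydronaphthalene-2-carboxylate | O=CC[C@@H]1C(C(=O)OC)=C[C@H](O)[C@@H]2C(C)(C)CCC[C@@]12C | intermediate
16 | methyl (1S,4S,4aR,8aS)-4-hydroxy-5,5,8a-trimethyl-1-[(2E)-3-methyl-4-oxobut-2-en-1-yl]-1,4,4a,5,6,7,8,8a-octahydronaphthalene-2-carboxylate | O=C/C(C)=C/C[C@@H]1C(C(=O)OC)=C[C@H](O)[C@@H]2C(C)(C)CCC[C@@]12C | intermediate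
17 | methyl (1S,4S,4aR,8aS)-4-hydroxy-5,5,8a-trimethyl-1-[(2E)-3-methylpenta-2,4-dien-1-yl]-1,4,4a,5,6,7,8,8a-octahydronaphthalene-2-carboxylate | C=C/C(C)=C/C[C@@H]1C(C(=O)OC)=C[C@H](O)[C@@H]2C(C)(C)CCC[C@@]12C | intermediate
18 | lithium (1S,4S,4aR,8aS)-4-hydroxy-5,5,8a-trimethyl-1-[(2E)-3-methylpenta-2,4-dien-1-yl]-1,4,4a,5,6,7,8,8a-octahydronaphthalene-2-carboxylate | [Li+].C=C/C(C)=C/C[C@@H]1C(C(=O)[O-])=C[C@H](O)[C@@H]2C(C)(C)CCC[C@@]12C | intermediate (not isolated)
19 | (1S,4S,4aR,8aS)-4-hydroxy-5,5,8a-trimethyl-1-[(2E)-3-methylpenta-2,4-dien-1-yl]-1,4,4a,5,6,7,8,8a-octahydronaphthalene-2-carboxylic acid | C=C/C(C)=C/C[C@@H]1C(C(=O)O)=C[C@H](O)[C@@H]2C(C)(C)CCC[C@@]12C | intermediate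
20 | acetic (1S,4S,4aR,8aS)-4-acetoxy-5,5,8a-trimethyl-1-[(2E)-3-methylpenta-2,4-dien-1-yl]-1,4,4a,5,6,7,8,8a-octahydronaphthalene-2-carboxylic anhydride | C=C/C(C)=C/C[C@@H]1C(C(=O)OC(C)=O)=C[C@H](OC(C)=O)[C@@H]2C(C)(C)CCC[C@@]12C | intermediate (not isolated)
21 | (1S,4S,4aR,8aS)-4-acetoxy-5,5,8a-trimethyl-1-[(2E)-3-methylpenta-2,4-dien-1-yl]-1,4,4a,5,6,7,8,8a-octahydronaphthalene-2-carboxylic acid (CNP0294871.1) | C=C/C(C)=C/C[C@@H]1C(C(=O)O)=C[C@H](OC(C)=O)[C@@H]2C(C)(C)CCC[C@@]12C | target

**Step count.** Total: 13 steps. Longest linear sequence: 12 steps (steps 1, 2 and 4 to 13, from ketone 1); step 3 prepares the ynoate in a side branch.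

**Steps most likely to fail**

Step 6. The tertiary C10 radical may be reduced by the iron hydride (net hydrogenation of the ring alkene) before it adds to the hindered, β-substituted acrylate terminus, and hydrogen-atom transfer to the acrylate may compete. The fallback sets out from 10 and generates the same radical with no metal hydride present. Markovnikov oxymercuration–demercuration (Hg(OAc)2, THF/H2O; NaBH4) would give the tertiary alcohol methyl (2Z)-2-{1-acetoxy-2-[(1R)-2-hydroxy-2,6,6-trimethylcyclohexyl]ethyl}-5,5-diethoxypent-2-enoate F1. Acylation with the chlorooxalate of N-hydroxyphthalimide (Et3N, DMAP, CH2Cl2) would give the N-phthalimidoyl oxalate of that alcohol F2. Visible-light photoredox reduction ([Ru(bpy)3](PF6)2, Hantzsch ester, i-Pr2NEt·HBF4, blue light) should fragment F2 to the C10 radical, which cyclizes as in step 6 and competes only with slow hydrogen donation from the Hantzsch ester. DBU then completes the loss of acetate, and the route is rejoined at 12.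

Step 7. Hydrogen abstraction may be unselective (the acetal C–H or the tertiary allylic C9–H), and once the ketone is in place the C9 hydrogen is vinylogously acidic, so epimerization at C9 may set in. The fallback sets out from 12 and oxygenates C6 by an ene reaction and [2,3] shift instead of a radical abstraction. SeO2 (cat.) with t-BuOOH in CH2Cl2 at rt should give methyl (1S,4aR,8aS)-1-(2,2-diethoxyethyl)-4-hydroxy-5,5,8a-trimethyl-1,4,4a,5,6,7,8,8a-octahydronaphthalene-2-carboxylate F3, as either or both C4 epimers. Dess–Martin periodinane (NaHCO3, CH2Cl2, 0 °C) would then oxidise it to 13, where the route is rejoined.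

Step 2. Transvinylation of the hindered secondary alcohol may stay incomplete, and thermal elimination to a diene may compete with the [3,3] shift. The fallback sets out from 2 and uses the orthoester (Johnson–Claisen) variant, which generates the ketene acetal in situ. MeC(OEt)3 with catalytic EtCO2H at 140 °C should give ethyl 2-[(1R)-2,6,6-trimethylcyclohex-2-en-1-yl]acetate F4 with the same transfer of configuration. Reduction with i-Bu2AlH (CH2Cl2, −78 °C) then gives 4, where the route is rejoined.

**Further compounds**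
F1 | step 6 | methyl (2Z)-2-{1-acetoxy-2-[(1R)-2-hydroxy-2,6,6-trimethylcyclohexyl]ethyl}-5,5-diethoxypent-2-enoate | COC(=O)/C(=C\CC(OCC)OCC)C(OC(C)=O)C[C@H]1C(C)(O)CCCC1(C)C
F2 | step 6 | N-phthalimidoyl oxalate of F1 | COC(=O)/C(=C\CC(OCC)OCC)C(OC(C)=O)C[C@H]1C(C)(OC(=O)C(=O)ON2C(=O)c3ccccc3C2=O)CCCC1(C)C
F3 | step 7 | methyl (1S,4aR,8aS)-1-(2,2-diethoxyethyl)-4-hydroxy-5,5,8a-trimethyl-1,4,4a,5,6,7,8,8a-octahydronaphthalene-2-carboxylate (C4 epimers) | CCOC(C[C@@H]1C(C(=O)OC)=CC(O)[C@@H]2C(C)(C)CCC[C@@]12C)OCC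
F4 | step 2 | ethyl 2-[(1R)-2,6,6-trimethylcyclohex-2-en-1-yl]acetate | CCOC(=O)C[C@H]1C(C)=CCCC1(C)C
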